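The closed, stirred vessel holds starting material, the limiting reagent, with partner in excess, and it is read for target.

| flask | starting material | partner | time |
|---|---|---|---|
| winter | 0.600 M | 1.80 M |  |
| autumn | 0.600 M | 2.70 M |  |
| midnight | 0.600 M | 1.80 M | 92 min |

| winter run: time / min | winter run: [target] / M | autumn run: time / min | autumn run: [target] / M |
|---|---|---|---|
| 1.0 | 0.0227 | 1.0 | 0.0308 |
| 3.1 | 0.0619 | 3.1 | 0.0949 |
| 5.9 | 0.1049 | 5.9 | 0.1543 |
| 9.4 | 0.1472 | 9.4 | 0.1951 |
| 13 | 0.1702 | 13 | 0.2269 |
| 18 | 0.1904 | 18 | 0.2497 |
| 23 | 0.2070 | 23 | 0.2532 |

(each reading ± 0.002 M)

- the exponent of [partner] in the starting rate at the charge of the winter run (at the point where two percent of the starting material have become target)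
- target in the midnight run at 92 min, as a share of the starting material charged

- Overall: starting material + partner -> target.
- Constant volume, constant temperature.
- "The second partner" is partner.
- An order is taken over about fifteen percent of the charge, up and down.

At 3.1 min the autumn reading stands at 1.53 times the winter reading, with 1.50 times the partner, so the order in partner reads 1.05.

Two times are set side by side for the midnight run. The first is the fall time, in which the rate of gaining target sinks by a factor e. The winter run gains 0.0378 /min of the charge up to its first reading and 0.00553 /min near 20.5 min, which reads as 10.7 min.

The second is the holding time. Carried from the first autumn reading, that fall leaves the autumn run gaining 0.00751 /min of the charge near 20.5 min, but the autumn readings show 0.00117 /min. My reckoning takes the gap as loss from 41.9% of the charge, which gives 66.1 min as the holding time, target present divided by target lost per minute, with the scatter of a small slope.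

At 92 min, the midnight run has passed 8.60 fall times but 1.39 holding times. By my reckoning, 35.2% of the target that the winter reading shows at 23 min stays in the midnight run at 92 min, which comes to 12.1% of the charge, plus target formed later.

The forecast gives an order of 1 (0.8 to 1.15) and 37% (35% to 40%), noting that “The midnight run matches the winter charge”.

The flask gives an order of 1.0 and 18.1%.

    starting material + partner → target (0.02220 /M/min)
    starting material + partner → side product (0.004842 /M/min)
    starting material → decomposed substrate (0.02388 /min)
    target → decomposed product (0.01410 /min)

Without the passing of target into decomposed product, the midnight run stands at 52.7% instead of 18.1%, a difference of 35 percentage points. At the holding time of 66.1 min, the 18.1% of the midnight run at 92 min reckons to a loss of 0.00274 /min of the charge, and the 30.7% of the midnight run without the passing of starting material into decomposed substrate reckons to 0.00464 /min.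

(The runs are simulated for substances that don't exist; the scatter is artificial.)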